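## Retrosynthetic overview

1. Locants: ring A arm C7–C8–C9, ring B arm C7'–C8'–C9'; ring 1 = C7, O, C9', C8', C8; ring 2 = C7', O, C9, C8, C8'; ring 3 = the dihydrofuran fused to ring B and carrying ring C. The strategy rests on C9: in ring 2 it is a bare CH2 bonded only to the C7' oxygen and to C8, while C8 and C7 can be the two carbons of an enol ether in ring 1.
2. Last disconnection: C8–C9 and C7–H. Ring 2 closes from a methoxymethyl ether on the C7' oxygen onto the C7=C8 enol ether of a 5-aryl-2,3-dihydrofuran, and hydride then sets C7 (step 17).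
3. Ring 1: the enol ether comes from a γ-lactone (C7 as carbonyl) by addition of the ring A aryllithium and dehydration; the lactone comes from an imide reduced next to a tert-butyl ester.
4. C7'–C8': auxiliary-controlled anti-aldol of a succinate imide with the ring B aldehyde.
5. Ring 3 is made first, as the 2,3-cis dihydrobenzofuran, by enantioselective Rh-carbenoid insertion into a benzylic C–H bond. Order of ring formation: ring 3, ring 1, ring 2.

Key step: step 17

Remark: read from the SMILES, the target has a 2,3-cis dihydrobenzofuran (2S,3S) and both aryl groups endo on the furofuran (7S,8S,7'S,8'S). Rh2(R-PTTL)4 and the (S)-benzyl auxiliary are assigned to this series from the recalled sense of such insertions and from the chelated-enolate model; the antipode would be used if either sense proved opposite.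

Shorthand in names: TIPS = triisopropylsilyl; ArA = 3-methoxy-4-(TIPS-oxy)phenyl (the pattern of rings A and C); ArB = (2S,3S)-7-methoxy-2-ArA-3-[(TIPS-oxy)methyl]-2,3-dihydrobenzofuran-5-yl.

## Route

Step 1
Reactants: 1 vanillin
Product: 2 3-methoxy-4-(triisopropylsilyloxy)benzaldehyde
Conditions: TIPSCl, imidazole, DMF, rt
Reagents that add atoms: triisopropylsilyl chloride, CC(C)[Si](Cl)(C(C)C)C(C)C
Why: Imidazole-promoted O-silylation of the phenol gives a base-robust aryl silyl ether that is carried to the last step.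

Step 2
Reactants: 2 3-methoxy-4-(triisopropylsilyloxy)benzaldehyde
Product: 3 [3-methoxy-4-(triisopropylsilyloxy)phenyl]methanol
Conditions: NaBH4, MeOH/THF, 0 °C
Reagents that add atoms: none
Why: Borohydride reduction of the aryl aldehyde to the benzylic alcohol leaves the aryl silyl ether untouched.

Step 3
Reactants: 3 [3-methoxy-4-(triisopropylsilyloxy)phenyl]methanol; 4 3-bromo-4-hydroxy-5-methoxybenzonitrile
Product: 5 3-bromo-5-methoxy-4-{[3-methoxy-4-(triisopropylsilyloxy)phenyl]methoxy}benzonitrile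
Conditions: PPh3, DIAD, THF, 0 °C to rt
Reagents that add atoms: none
Why: Mitsunobu etherification couples the acidic cyanophenol with the activated benzylic alcohol under neutral conditions, which avoids carbonate bases that would attack the aryl silyl ether.

Step 4
Reactants: 5 3-bromo-5-methoxy-4-{[3-methoxy-4-(triisopropylsilyloxy)phenyl]methoxy}benzonitrile
Product: 6 tert-butyl 2-(5-cyano-3-methoxy-2-{[3-methoxy-4-(triisopropylsilyloxy)phenyl]methoxy}phenyl)acetate
Conditions: BrZnCH2CO2t-Bu, Pd(dba)2 (2 mol %), P(t-Bu)3 (2 mol %), THF, rt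
Reagents that add atoms: 2-tert-butoxy-2-oxoethylzinc bromide, CC(C)(C)OC(=O)C[Zn]Br
Why: Pd-catalysed α-arylation of the Reformatsky reagent (Negishi-type coupling through zerovalent palladium) exchanges the aryl bromide for the acetate unit at room temperature without added base, conditions under which the nitrile and the silyl ether are inert.

Step 5
Reactants: 6 tert-butyl 2-(5-cyano-3-methoxy-2-{[3-methoxy-4-(triisopropylsilyloxy)phenyl]methoxy}phenyl)acetate
Product: 7 tert-butyl 2-(5-cyano-3-methoxy-2-{[3-methoxy-4-(triisopropylsilyloxy)phenyl]methoxy}phenyl)-2-diazoacetate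
Conditions: p-ABSA, DBU, MeCN, 0 °C to rt
Reagents that add atoms: 4-acetamidobenzenesulfonyl azide, CC(=O)Nc1ccc(cc1)S(=O)(=O)N=[N+]=[N-]
Why: Regitz diazo transfer to the benzylic ester α-carbon gives the donor/acceptor diazo ester.

Step 6
Reactants: 7 tert-butyl 2-(5-cyano-3-methoxy-2-{[3-methoxy-4-(triisopropylsilyloxy)phenyl]methoxy}phenyl)-2-diazoacetate
Product: 8 tert-butyl (2S,3R)-5-cyano-7-methoxy-2-[3-methoxy-4-(triisopropylsilyloxy)phenyl]-2,3-dihydrobenzofuran-3-carboxylate (2,3-cis)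
Conditions: Rh2(R-PTTL)4 [dirhodium tetrakis(N-phthaloyl-(R)-tert-leucinate)] (1 mol %), PhMe, −60 °C
Reagents that add atoms: none
Why: Dirhodium-carboxylate-catalysed intramolecular 1,5 C–H insertion of the aryl ester carbenoid into the ether-activated benzylic C–H bond closes ring 3, the concerted insertion giving the 2,3-cis isomer and the phthaloyl-tert-leucinate ligands choosing between the two enantiotopic benzylic hydrogens to set C2 (S) and C3 (R).

Step 7
Reactants: 8 tert-butyl (2S,3R)-5-cyano-7-methoxy-2-[3-methoxy-4-(triisopropylsilyloxy)phenyl]-2,3-dihydrobenzofuran-3-carboxylate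
Product: 10 (2S,3S)-3-(hydroxymethyl)-7-methoxy-2-[3-methoxy-4-(triisopropylsilyloxy)phenyl]-2,3-dihydrobenzofuran-5-carbaldehyde, via aluminium aldimine 9 (not isolated)
Conditions: i-Bu2AlH (4.5 equiv), CH2Cl2, −78 to 0 °C; aq. potassium sodium tartrate, then SiO2
Reagents that add atoms: water, O
Why: Hydride reduction with i-Bu2AlH takes the tert-butyl ester to the primary alcohol without a base that could epimerise C3 and stops at the N-aluminated aldimine for the nitrile, which hydrolyses to the aldehyde on work-up.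

Step 8
Reactants: 10 (2S,3S)-3-(hydroxymethyl)-7-methoxy-2-[3-methoxy-4-(triisopropylsilyloxy)phenyl]-2,3-dihydrobenzofuran-5-carbaldehyde
Product: 11 (2S,3S)-7-methoxy-2-[3-methoxy-4-(triisopropylsilyloxy)phenyl]-3-[(triisopropylsilyloxy)methyl]-2,3-dihydrobenzofuran-5-carbaldehyde (ArB–CHO)
Conditions: TIPSCl, imidazole, DMAP (cat.), DMF, rt
Reagents that add atoms: triisopropylsilyl chloride, CC(C)[Si](Cl)(C(C)C)C(C)C
Why: Imidazole-promoted silylation protects the primary alcohol and does not touch the non-enolisable aldehyde.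

Step 9
Reactants: 12 4-tert-butoxy-4-oxobutanoic acid; 13 (S)-4-benzyloxazolidin-2-one
Product: 15 tert-butyl 4-[(4S)-4-benzyl-2-oxooxazolidin-3-yl]-4-oxobutanoate, via mixed pivalic anhydride 14 (not isolated)
Conditions: PivCl, Et3N, THF, −20 °C; then 13, LiCl, rt
Reagents that add atoms: none
Why: N-acylation of the oxazolidinone by the pivaloyl mixed anhydride under LiCl/Et3N activation takes place at the less hindered succinyl carbonyl.

Step 10
Reactants: 11 ArB–CHO; 15 tert-butyl 4-[(4S)-4-benzyl-2-oxooxazolidin-3-yl]-4-oxobutanoate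
Product: 17 tert-butyl (3R)-4-[(4S)-4-benzyl-2-oxooxazolidin-3-yl]-3-[(S)-hydroxy(ArB)methyl]-4-oxobutanoate, via trimethylsilyl ether 16 (not isolated)
Conditions: MgCl2 (0.2 equiv), Et3N, TMSCl, EtOAc, rt; then citric acid, MeOH, 0 °C
Reagents that add atoms: none
Why: Magnesium halide-catalysed direct anti-aldol of the N-acyloxazolidinone, in which soft enolisation gives the chelated Z-enolate, the aldehyde adds to the face opposite the benzyl group through a boat-like transition state and silylation of the aldolate turns the catalyst over, should set C8' (3R) and C7' (S) in the anti relationship and turn any minor enantiomer of 11 into a separable diastereomer.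

Step 11
Reactants: 17 tert-butyl (3R)-4-[(4S)-4-benzyl-2-oxooxazolidin-3-yl]-3-[(S)-hydroxy(ArB)methyl]-4-oxobutanoate
Product: 18 tert-butyl (3R)-4-[(4S)-4-benzyl-2-oxooxazolidin-3-yl]-3-[(S)-(methoxymethoxy)(ArB)methyl]-4-oxobutanoate
Conditions: MOMCl, i-Pr2NEt, Bu4NI (cat.), CH2Cl2, 0 to 40 °C
Reagents that add atoms: chloromethyl methyl ether, COCCl
Why: O-alkylation of the secondary benzylic alcohol with the chloromethyl ether under a hindered amine base installs the formaldehyde acetal that later delivers C9, under conditions too weakly basic for retro-aldol cleavage.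

Step 12
Reactants: 18 tert-butyl (3R)-4-[(4S)-4-benzyl-2-oxooxazolidin-3-yl]-3-[(S)-(methoxymethoxy)(ArB)methyl]-4-oxobutanoate
Product: 19 tert-butyl (3S)-4-hydroxy-3-[(S)-(methoxymethoxy)(ArB)methyl]butanoate
Conditions: LiBH4, MeOH (1 equiv), THF, 0 °C
Reagents that add atoms: none
Why: Reductive cleavage of the imide by LiBH4 is faster than reduction of the tert-butyl ester, so C9' becomes the primary alcohol and the auxiliary is released while the ester is kept.

Step 13
Reactants: 19 tert-butyl (3S)-4-hydroxy-3-[(S)-(methoxymethoxy)(ArB)methyl]butanoate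
Product: 20 (4S)-4-[(S)-(methoxymethoxy)(ArB)methyl]dihydrofuran-2(3H)-one
Conditions: KOt-Bu (0.2 equiv), THF, 0 °C
Reagents that add atoms: none
Why: Alkoxide-catalysed intramolecular transesterification (5-exo-trig lactonisation) closes ring 1 at the lactone oxidation level without the acid that the benzylic acetal and ring 3 would not tolerate.

Step 14
Reactants: 21 4-bromo-2-methoxyphenol
Product: 22 (4-bromo-2-methoxyphenoxy)triisopropylsilane
Conditions: TIPSCl, imidazole, DMF, rt
Reagents that add atoms: triisopropylsilyl chloride, CC(C)[Si](Cl)(C(C)C)C(C)C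
Why: Imidazole-promoted O-silylation masks the phenol before the halogen–metal exchange.

Step 15
Reactants: 22 (4-bromo-2-methoxyphenoxy)triisopropylsilane; 20 (4S)-4-[(S)-(methoxymethoxy)(ArB)methyl]dihydrofuran-2(3H)-one
Product: 24 (4S)-2-ArA-4-[(S)-(methoxymethoxy)(ArB)methyl]tetrahydrofuran-2-ol (anomer mixture), via aryllithium 23 (not isolated)
Conditions: 22, n-BuLi, THF, −78 °C; then 20, −78 °C; H2O
Reagents that add atoms: none
Why: Bromine–lithium exchange followed by 1,2-addition of the aryllithium to the γ-lactone stops at the lithium hemiketalate at low temperature, so a single ring A unit is attached to C7.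

Step 16
Reactants: 24 (4S)-2-ArA-4-[(S)-(methoxymethoxy)(ArB)methyl]tetrahydrofuran-2-ol
Product: 25 (3S)-5-ArA-3-[(S)-(methoxymethoxy)(ArB)methyl]-2,3-dihydrofuran
Conditions: PPTS (5 mol %), 4 Å MS, PhMe, 50 °C; Et3N
Reagents that add atoms: none
Why: Acid-catalysed dehydration of the cyclic hemiketal through the aryl-stabilised oxocarbenium ion can lose a proton only from C8 and so should give the conjugated C7=C8 enol ether as one regioisomer.

Step 17
Reactants: 25 (3S)-5-ArA-3-[(S)-(methoxymethoxy)(ArB)methyl]-2,3-dihydrofuran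
Product: 27 tris(triisopropylsilyl) ether of the target [(7S,8S,7'S,8'S)-furofuran with ArA on C7 and ArB on C7'], via oxocarbenium triflate 26 (not isolated)
Conditions: TMSOTf (1.2 equiv), 2,6-di-tert-butyl-4-methylpyridine (2.5 equiv), 4 Å MS, CH2Cl2, −78 to −40 °C; then Et3SiH (5 equiv), −78 °C
Reagents that add atoms: none
Why: Proposed new method: TMSOTf silylates the terminal methoxy oxygen of the formaldehyde acetal, loss of MeOSiMe3 leaves the oxocarbenium ion C7'–O=C9H2, the enol ether attacks it through C8 and the charge moves to C7, where ring A and the ring 1 oxygen stabilise it until Et3SiH delivers hydride. The closest known reaction type is the Lewis acid-promoted cyclisation of mixed acetals of dihydrofuryl alcohols onto the ring enol ether followed by Et3SiH reduction of the furofuranyl acetal, used for furofurans with endo aryl groups, together with acetal-initiated cyclisations that start from alkoxymethyl ethers; new here are the formaldehyde acetal as initiator and the aryl-bearing enol ether carbon. Ring 2 (C7', O, C9, C8, C8') closes in a 5-endo-trig mode with respect to the C9=O oxocarbenium bond and exo with respect to the C7=C8 enol ether. C8 is set by the tether, because C9 hangs from C8' through two atoms and can reach only the syn face of the dihydrofuran, which gives the cis ring fusion; C7 is set by hydride attack on the convex face of the cis-fused bicyclic cation, which puts ring A endo. The step needs ionisation of the acetal in preference to the electron-rich benzylic C7'–O and C2–O bonds and to protonation of the enol ether: the terminal methoxy oxygen is the most basic and least hindered site, the hindered pyridine in excess removes triflic acid, the temperature is kept low, and the silane is withheld until the C8–C9 bond exists so that neither the first oxocarbenium ion nor a protonated enol ether is reduced.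

Step 18
Reactants: 27 tris(triisopropylsilyl) ether of the target
Product: 28 CNP0303197.1 (target)
Conditions: TBAF, AcOH (1:1, 5 equiv), THF, 0 °C to rt
Reagents that add atoms: none
Why: Fluoride-mediated cleavage of the three silyl ethers is buffered with acetic acid so that no free phenoxide can open ring 3 or the furofuran through a quinone methide.

## Compound list

1 | vanillin | COc1cc(C=O)ccc1O | starting material
2 | 3-methoxy-4-(triisopropylsilyloxy)benzaldehyde | COc1cc(C=O)ccc1O[Si](C(C)C)(C(C)C)C(C)C | intermediate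
3 | [3-methoxy-4-(triisopropylsilyloxy)phenyl]methanol | COc1cc(CO)ccc1O[Si](C(C)C)(C(C)C)C(C)C | intermediate
4 | 3-bromo-4-hydroxy-5-methoxybenzonitrile | COc1cc(C#N)cc(Br)c1O | starting material
5 | 3-bromo-5-methoxy-4-{[3-methoxy-4-(triisopropylsilyloxy)phenyl]methoxy}benzonitrile | COc1cc(C#N)cc(Br)c1OCc1ccc(O[Si](C(C)C)(C(C)C)C(C)C)c(OC)c1 | intermediate
6 | tert-butyl 2-(5-cyano-3-methoxy-2-{[3-methoxy-4-(triisopropylsilyloxy)phenyl]methoxy}phenyl)acetate | COc1cc(C#N)cc(CC(=O)OC(C)(C)C)c1OCc1ccc(O[Si](C(C)C)(C(C)C)C(C)C)c(OC)c1 | intermediate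
7 | tert-butyl 2-(5-cyano-3-methoxy-2-{[3-methoxy-4-(triisopropylsilyloxy)phenyl]methoxy}phenyl)-2-diazoacetate | COc1cc(C#N)cc(C(=[N+]=[N-])C(=O)OC(C)(C)C)c1OCc1ccc(O[Si](C(C)C)(C(C)C)C(C)C)c(OC)c1 | intermediate
8 | tert-butyl (2S,3R)-5-cyano-7-methoxy-2-[3-methoxy-4-(triisopropylsilyloxy)phenyl]-2,3-dihydrobenzofuran-3-carboxylate (cis) | N#Cc1cc(OC)c2c(c1)[C@@H](C(=O)OC(C)(C)C)[C@@H](c1ccc(O[Si](C(C)C)(C(C)C)C(C)C)c(OC)c1)O2 | intermediate
9 | N,O-bis(diisobutylaluminium) aldimine alkoxide of 10 | CC(C)C[Al](CC(C)C)N=Cc1cc(OC)c2c(c1)[C@@H](CO[Al](CC(C)C)CC(C)C)[C@@H](c1ccc(O[Si](C(C)C)(C(C)C)C(C)C)c(OC)c1)O2 | intermediate (not isolated)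
10 | (2S,3S)-3-(hydroxymethyl)-7-methoxy-2-[3-methoxy-4-(triisopropylsilyloxy)phenyl]-2,3-dihydrobenzofuran-5-carbaldehyde (cis) | O=Cc1cc(OC)c2c(c1)[C@@H](CO)[C@@H](c1ccc(O[Si](C(C)C)(C(C)C)C(C)C)c(OC)c1)O2 | intermediate
11 | (2S,3S)-7-methoxy-2-[3-methoxy-4-(triisopropylsilyloxy)phenyl]-3-[(triisopropylsilyloxy)methyl]-2,3-dihydrobenzofuran-5-carbaldehyde (ArB–CHO) | O=Cc1cc(OC)c2c(c1)[C@@H](CO[Si](C(C)C)(C(C)C)C(C)C)[C@@H](c1ccc(O[Si](C(C)C)(C(C)C)C(C)C)c(OC)c1)O2 | intermediate
12 | 4-tert-butoxy-4-oxobutanoic acid | CC(C)(C)OC(=O)CCC(=O)O | starting material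
13 | (S)-4-benzyloxazolidin-2-one | O=C1N[C@@H](Cc2ccccc2)CO1 | starting material
14 | 4-tert-butoxy-4-oxobutanoic pivalic anhydride | CC(C)(C)OC(=O)CCC(=O)OC(=O)C(C)(C)C | intermediate (not isolated)
15 | tert-butyl 4-[(4S)-4-benzyl-2-oxooxazolidin-3-yl]-4-oxobutanoate | CC(C)(C)OC(=O)CCC(=O)N1C(=O)OC[C@@H]1Cc1ccccc1 | intermediate
16 | trimethylsilyl ether of 17 | CC(C)(C)OC(=O)C[C@H]([C@H](O[Si](C)(C)C)c1cc(OC)c2c(c1)[C@@H](CO[Si](C(C)C)(C(C)C)C(C)C)[C@@H](c1ccc(O[Si](C(C)C)(C(C)C)C(C)C)c(OC)c1)O2)C(=O)N1C(=O)OC[C@@H]1Cc1ccccc1 | intermediate (not isolated)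
17 | tert-butyl (3R)-4-[(4S)-4-benzyl-2-oxooxazolidin-3-yl]-3-[(S)-hydroxy(ArB)methyl]-4-oxobutanoate (anti) | CC(C)(C)OC(=O)C[C@H]([C@H](O)c1cc(OC)c2c(c1)[C@@H](CO[Si](C(C)C)(C(C)C)C(C)C)[C@@H](c1ccc(O[Si](C(C)C)(C(C)C)C(C)C)c(OC)c1)O2)C(=O)N1C(=O)OC[C@@H]1Cc1ccccc1 | intermediate
18 | tert-butyl (3R)-4-[(4S)-4-benzyl-2-oxooxazolidin-3-yl]-3-[(S)-(methoxymethoxy)(ArB)methyl]-4-oxobutanoate | CC(C)(C)OC(=O)C[C@H]([C@H](OCOC)c1cc(OC)c2c(c1)[C@@H](CO[Si](C(C)C)(C(C)C)C(C)C)[C@@H](c1ccc(O[Si](C(C)C)(C(C)C)C(C)C)c(OC)c1)O2)C(=O)N1C(=O)OC[C@@H]1Cc1ccccc1 | intermediate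
19 | tert-butyl (3S)-4-hydroxy-3-[(S)-(methoxymethoxy)(ArB)methyl]butanoate | CC(C)(C)OC(=O)C[C@H]([C@H](OCOC)c1cc(OC)c2c(c1)[C@@H](CO[Si](C(C)C)(C(C)C)C(C)C)[C@@H](c1ccc(O[Si](C(C)C)(C(C)C)C(C)C)c(OC)c1)O2)CO | intermediate
20 | (4S)-4-[(S)-(methoxymethoxy)(ArB)methyl]dihydrofuran-2(3H)-one | O=C1C[C@H]([C@H](OCOC)c2cc(OC)c3c(c2)[C@@H](CO[Si](C(C)C)(C(C)C)C(C)C)[C@@H](c2ccc(O[Si](C(C)C)(C(C)C)C(C)C)c(OC)c2)O3)CO1 | intermediate
21 | 4-bromo-2-methoxyphenol | COc1cc(Br)ccc1O | starting material
22 | (4-bromo-2-methoxyphenoxy)triisopropylsilane | COc1cc(Br)ccc1O[Si](C(C)C)(C(C)C)C(C)C | intermediate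
23 | [3-methoxy-4-(triisopropylsilyloxy)phenyl]lithium | COc1cc([Li])ccc1O[Si](C(C)C)(C(C)C)C(C)C | intermediate (not isolated)
24 | (4S)-2-ArA-4-[(S)-(methoxymethoxy)(ArB)methyl]tetrahydrofuran-2-ol, anomer mixture | COc1cc(C2(O)C[C@H]([C@H](OCOC)c3cc(OC)c4c(c3)[C@@H](CO[Si](C(C)C)(C(C)C)C(C)C)[C@@H](c3ccc(O[Si](C(C)C)(C(C)C)C(C)C)c(OC)c3)O4)CO2)ccc1O[Si](C(C)C)(C(C)C)C(C)C | intermediate
25 | (3S)-5-ArA-3-[(S)-(methoxymethoxy)(ArB)methyl]-2,3-dihydrofuran (key-step precursor) | COc1cc(C2=C[C@H]([C@H](OCOC)c3cc(OC)c4c(c3)[C@@H](CO[Si](C(C)C)(C(C)C)C(C)C)[C@@H](c3ccc(O[Si](C(C)C)(C(C)C)C(C)C)c(OC)c3)O4)CO2)ccc1O[Si](C(C)C)(C(C)C)C(C)C | intermediate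
26 | cis-fused furofuranyl oxocarbenium triflate (cation at C7) | COc1cc(C2=[O+]C[C@@H]3[C@H]2CO[C@@H]3c2cc(OC)c3c(c2)[C@@H](CO[Si](C(C)C)(C(C)C)C(C)C)[C@@H](c2ccc(O[Si](C(C)C)(C(C)C)C(C)C)c(OC)c2)O3)ccc1O[Si](C(C)C)(C(C)C)C(C)C.[O-]S(=O)(=O)C(F)(F)F | intermediate (not isolated)
27 | tris(triisopropylsilyl) ether of the target, (7S,8S,7'S,8'S) | COc1cc([C@H]2OC[C@@H]3[C@H]2CO[C@@H]3c2cc(OC)c3c(c2)[C@@H](CO[Si](C(C)C)(C(C)C)C(C)C)[C@@H](c2ccc(O[Si](C(C)C)(C(C)C)C(C)C)c(OC)c2)O3)ccc1O[Si](C(C)C)(C(C)C)C(C)C | intermediate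
28 | CNP0303197.1 | COc1cc([C@H]2OC[C@@H]3[C@H]2CO[C@@H]3c2cc(OC)c3c(c2)[C@@H](CO)[C@@H](c2ccc(O)c(OC)c2)O3)ccc1O | target

## Step count and risks

Total: 18 steps. Longest linear sequence: 16 steps (steps 1–8, 10–13, 15–18, from vanillin).

Steps most likely to fail:

1. Step 17 (labelled). The acetal may ionise more slowly than the electron-rich benzylic C7'–O bond or the C2–O bond of ring 3, or the enol ether may be protonated and oligomerise, with epimerisation or loss of material. The fallback closes both rings by oxygen alkylation and uses only known chemistry (lactone-enolate aldol, hydride reduction, cycloetherification through primary sulfonates). It sets out from lactone 20 and aldehyde 2.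
   - The lithium enolate of 20 (LiN(SiMe3)2, THF, −78 °C) adds to 2 to give the trans-α,β-disubstituted hydroxy lactone F1. The lactone carbonyl carbon is now the future C9 and the new carbinol is C7. The anti adduct is expected from the cyclic E-enolate through a chair transition state, with the new arm trans to the C8' arm.
   - LiAlH4 (THF, 0 °C) opens F1 to triol F2, and ZnBr2/n-PrSH (CH2Cl2, 0 °C) removes the methoxymethyl group to give tetrol F3.
   - MsCl (2.1 equiv), pyridine, 0 °C sulfonylates the two primary alcohols to dimesylate F4. On warming, the C7 oxygen closes onto C9' and the C7' oxygen onto C9; the other pairing would give four-membered rings. Substitution takes place at the primary carbons, so C7 and C7' keep their configuration and both aryl groups end endo.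
   - The product is tris-silyl ether 27, where the route is rejoined.

2. Step 10. The catalytic magnesium enolate may fail to turn over with the hindered, electron-rich aldehyde, or the anti/syn or facial selectivity may erode. The fallback replaces catalytic soft enolisation with a preformed enolate and an externally activated aldehyde. Imide 15 with Bu2BOTf/i-Pr2NEt (CH2Cl2, −78 to 0 °C) gives the dibutylboron Z-enolate F5, and aldehyde 11 precomplexed with Et2AlCl is added at −78 °C. The chelated boron enolate should react through an open transition state on the face away from the benzyl group and give the same anti adduct 17 directly as the free alcohol, where the route is rejoined.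

3. Step 16. The acid needed for dehydration may hydrolyse or oligomerise the electron-rich enol ether, or strip the acetal. The fallback makes the enol ether under basic conditions by cross-coupling and bypasses lactol 24. Lactone 20 with KN(SiMe3)2 and (PhO)2P(O)Cl (THF, −78 °C) gives ketene acetal phosphate F6. Aryllithium 23 is quenched with 2-isopropoxy-4,4,5,5-tetramethyl-1,3,2-dioxaborolane to give boronate F7. Suzuki–Miyaura coupling (Pd(PPh3)4, K3PO4, dioxane, 60 °C) joins F6 and F7 to dihydrofuran 25, where the route is rejoined.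

## Further compounds

F1 | step 17 | (3R,4S)-3-[(S)-hydroxy(ArA)methyl]-4-[(S)-(methoxymethoxy)(ArB)methyl]dihydrofuran-2(3H)-one (3,4-trans) | O=C1OC[C@@H]([C@H](OCOC)c2cc(OC)c3c(c2)[C@@H](CO[Si](C(C)C)(C(C)C)C(C)C)[C@@H](c2ccc(O[Si](C(C)C)(C(C)C)C(C)C)c(OC)c2)O3)[C@@H]1[C@H](O)c1ccc(O[Si](C(C)C)(C(C)C)C(C)C)c(OC)c1
F2 | step 17 | triol from reduction of F1: 2-[(S)-hydroxy(ArA)methyl]-3-[(S)-(methoxymethoxy)(ArB)methyl]butane-1,4-diol | OC[C@@H]([C@H](OCOC)c1cc(OC)c2c(c1)[C@@H](CO[Si](C(C)C)(C(C)C)C(C)C)[C@@H](c1ccc(O[Si](C(C)C)(C(C)C)C(C)C)c(OC)c1)O2)[C@@H](CO)[C@H](O)c1ccc(O[Si](C(C)C)(C(C)C)C(C)C)c(OC)c1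
F3 | step 17 | tetrol: 2-[(S)-hydroxy(ArA)methyl]-3-[(S)-hydroxy(ArB)methyl]butane-1,4-diol | OC[C@@H]([C@H](O)c1cc(OC)c2c(c1)[C@@H](CO[Si](C(C)C)(C(C)C)C(C)C)[C@@H](c1ccc(O[Si](C(C)C)(C(C)C)C(C)C)c(OC)c1)O2)[C@@H](CO)[C@H](O)c1ccc(O[Si](C(C)C)(C(C)C)C(C)C)c(OC)c1
F4 | step 17 | 1,4-dimethanesulfonate of F3 | CS(=O)(=O)OC[C@@H]([C@H](O)c1cc(OC)c2c(c1)[C@@H](CO[Si](C(C)C)(C(C)C)C(C)C)[C@@H](c1ccc(O[Si](C(C)C)(C(C)C)C(C)C)c(OC)c1)O2)[C@@H](COS(C)(=O)=O)[C@H](O)c1ccc(O[Si](C(C)C)(C(C)C)C(C)C)c(OC)c1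
F5 | step 10 | dibutylboron Z-enolate of imide 15 | CC(C)(C)OC(=O)C/C=C(\OB(CCCC)CCCC)N1C(=O)OC[C@@H]1Cc1ccccc1
F6 | step 16 | diphenyl (3S)-3-[(S)-(methoxymethoxy)(ArB)methyl]-2,3-dihydrofuran-5-yl phosphate | O=P(Oc1ccccc1)(Oc1ccccc1)OC1=C[C@H]([C@H](OCOC)c2cc(OC)c3c(c2)[C@@H](CO[Si](C(C)C)(C(C)C)C(C)C)[C@@H](c2ccc(O[Si](C(C)C)(C(C)C)C(C)C)c(OC)c2)O3)CO1
F7 | step 16 | 2-[3-methoxy-4-(triisopropylsilyloxy)phenyl]-4,4,5,5-tetramethyl-1,3,2-dioxaborolane | COc1cc(B2OC(C)(C)C(C)(C)O2)ccc1O[Si](C(C)C)(C(C)C)C(C)C
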